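If I wanted mono adduct from the oak flask, my rule of thumb was to stop as the substrate readings ran low and to expect a steady share of the substrate lost to be standing as mono adduct.

| flask | substrate | gas | remark | time |
|---|---|---|---|---|
| oak | 1.5 M | 200 mM (held) | the very flask that is asked about, followed so far |  |
| ash | 3 M | 200 mM (held) | run made earlier |  |
| flask | 1.5 M | 200 mM (held) |  | 50 min |

| run | time / min | mono adduct / % | substrate / % |
|---|---|---|---|
| oak | 0.667 | 25.9 | 69.3 |
| oak | 1.33 | 46.7 | 38.5 |
| oak | 2.00 | 67.2 | 17.1 |
| oak | 4.00 | 61.0 | 0.8 |
| oak | 6.00 | 39.8 | 0 |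
| oak | 12.0 | 10.0 | 0 |
| oak | 20.0 | 0 | 1.0 |
| ash | 0.667 | 11.7 | 83.7 |
| ash | 1.33 | 27.2 | 68.0 |
| ash | 3.00 | 53.6 | 30.7 |
| ash | 6.00 | 66.5 | 0 |
| ash | 12.0 | 22.3 | 0.2 |
| ash | 25.0 | 0.3 | 0 |
| ash | 50.0 | 1.9 | 0.3 |

(each reading ± 1 percentage point)

- when, up to 50 min, the flask holds most mono adduct
- the amount of mono adduct, in percent of the substrate charged, at that time

The ash run at 3.00 min held 53.6 % mono adduct with 30.7 % substrate left, a share of 77.3 %. The oak run at 2.00 min gave 81.1 %, though ash had twice the charge. I carried the lower figure, as the cautious choice, and called it the net selectivity, the mono adduct standing per substrate lost.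

The rule needs substrate still being lost, so I looked for its border. Between its first and third readings, the ash run lost substrate at 0.682 M min⁻¹ on average, and the oak charge divided by that ash rate is 2.20 min. The oak reading at 4.00 min lay past that border: the rule gave 76.7 %, but the reading was 61.0 %. My own reckoning was therefore a peak a little after 2.20 min, near 77.3 %.

The forecast differed, with 71 % at 2.7 min, and it held that “mono is consumed roughly ten times more slowly than substrate”.

The oak flask gave 74.4 % at 2.67 min, 3.4 percentage points above the forecast, which held. At that time 1.66 % substrate remained, so my net selectivity gave 76.0 %, 1.7 points above the flask.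

    substrate + coupling partner → mono adduct + by-product (k = 0.966 M⁻¹ s⁻¹)
    substrate + coupling partner → other mono adduct + by-product (k = 0.241 M⁻¹ s⁻¹)
    coupling partner + mono adduct → bis adduct + by-product (k = 0.0216 M⁻¹ s⁻¹)
    coupling partner + other mono adduct → bis adduct + by-product (k = 0.589 M⁻¹ s⁻¹)
    gas ⇌ coupling partner, rate k5*(csat - [coupling partner]) (kL = 0.0641 s⁻¹)

In the neighbouring flask with 0.60 M of substrate, the net selectivity again pointed to about 77.3 % at the peak. The computed neighbour reached 74.4 %, level with the oak flask.

(The numbers in the tables stem from a simulated flask on assumed constants; the scatter is artificial.)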